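**Retrosynthetic overview**
1. Target 20 is a trans-decalin (ring A = C1–C5 + C10, ring B = C5–C10). The plan rests on C10, the quaternary methyl carbon shared by both rings, which lies next to the chain-bearing C9–H and must carry its methyl cis to that chain.
2. Late stage: C8=CH2 by Wittig reaction of a C8 ketone stored as a dioxolane; 3β-OH from the C3 ketone; the C4 gem-dimethyl pair and 5α-H from a 4-methyl-4-en-3-one by reductive methylation.
3. Key disconnection: ring A by Robinson annulation of ethyl vinyl ketone (C1–C10 Michael bond, then C4=C5 aldol condensation) onto the regiodefined C5=C10 enolate of a ring B ketone that already carries the whole C9 chain.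
4. That enolate, held as its silyl enol ether 10, comes from copper-catalysed asymmetric conjugate addition of homofarnesylmagnesium bromide to the 2-methyl enone ketal 3 (sets C9). Enone 3 comes from ketal enone 1 by iodination and Suzuki methylation; the chain comes from farnesyl bromide by one-carbon homologation.
5. Ring order: ring B is bought as the six-membered ketal 1; ring A is closed in step 7.

Key step: step 7

Remarks
- Numbering: ring carbons are numbered as in the target (C3 carbinol, C4 gem-dimethyl, C8 methylene carbon, C9 chain carbon, C10 angular methyl). HF = homofarnesyl = (3E,7E)-4,8,12-trimethyltrideca-3,7,11-trien-1-yl.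
- Ligand L1 = O,O′-[(S)-1,1′-binaphthyl-2,2′-diyl] N,N-bis[(R)-1-phenylethyl]phosphoramidite.
- Assumption: (S,R,R)-L1 is taken to deliver the chain to the enone face that gives (6R)-10; if a pilot run shows the opposite sense, its (R,S,S) enantiomer is used.
- Assumption: ketal enone 1 is taken as a catalogue compound.

**Route**

Step 1
Reactants: 1 1,4-dioxaspiro[4.5]dec-6-en-8-one
Product: 2 7-iodo-1,4-dioxaspiro[4.5]dec-6-en-8-one
Conditions: I2, pyridine, CH2Cl2, 0 °C → rt
Reagents that add atoms: iodine, II
Why: α-Iodination of a cyclic enone (conjugate addition of pyridine, iodination of the resulting enolate, E1cB loss of pyridine) should mark the only enone α-position, C7, and the base-buffered medium leaves the ketal intact.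

Step 2
Reactants: 2 7-iodo-1,4-dioxaspiro[4.5]dec-6-en-8-one
Product: 3 7-methyl-1,4-dioxaspiro[4.5]dec-6-en-8-one
Conditions: MeB(OH)2, PdCl2(dppf) (5 mol %; dppf = 1,1′-bis(diphenylphosphino)ferrocene), K2CO3, dioxane/H2O, 80 °C
Reagents that add atoms: methylboronic acid, CB(O)O
Why: Suzuki–Miyaura cross-coupling (oxidative addition of zerovalent palladium into the C7–I bond, transmetalation of methyl, reductive elimination) should place the future C10 methyl exactly at C7 with no regiochemical ambiguity.

Step 3
Reactants: 4 (2E,6E)-farnesyl bromide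
Product: 5 dimethyl(propan-2-yloxy)[(3E,7E)-4,8,12-trimethyltrideca-3,7,11-trien-1-yl]silane
Conditions: iPrO(Me)2SiCH2MgCl (from ClCH2SiMe2(OiPr) and Mg, THF), Li2CuCl4 (3 mol %), THF, 0 °C
Reagents that add atoms: (isopropoxydimethylsilyl)methylmagnesium chloride, CC(C)O[Si](C)(C)C[Mg]Cl
Why: Copper-catalysed cross-coupling of an allylic bromide with an α-silyl Grignard reagent (a hydroxymethyl anion equivalent) should occur at the primary carbon, since attack at the γ-carbon would build a quaternary centre, and so adds the one missing chain carbon with the 2E geometry kept.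

Step 4
Reactants: 5 dimethyl(propan-2-yloxy)(homofarnesyl)silane
Product: 6 (3E,7E)-homofarnesol, (3E,7E)-4,8,12-trimethyltrideca-3,7,11-trien-1-ol
Conditions: 30% H2O2, KF, KHCO3, THF/MeOH, rt
Reagents that add atoms: hydrogen peroxide, OO
Why: Tamao–Fleming oxidation (peroxide attack on the fluoride-activated alkoxysilane, then 1,2-shift of the alkyl group from silicon to oxygen) should give the primary alcohol, and basic hydrogen peroxide does not epoxidise the isolated trisubstituted alkenes.

Step 5
Reactants: 6 (3E,7E)-homofarnesol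
Product: 7 (3E,7E)-homofarnesyl bromide, (3E,7E)-1-bromo-4,8,12-trimethyltrideca-3,7,11-triene
Conditions: CBr4, PPh3, CH2Cl2, 0 °C
Reagents that add atoms: tetrabromomethane, BrC(Br)(Br)Br
Why: The Appel reaction (SN2 displacement of the alkoxyphosphonium ion by bromide) under neutral conditions should give the homoallylic bromide without touching the alkene geometry.

Step 6
Reactants: 3 7-methyl-1,4-dioxaspiro[4.5]dec-6-en-8-one; 7 (3E,7E)-homofarnesyl bromide
Product: 10 trimethyl{[(6R)-7-methyl-6-HF-1,4-dioxaspiro[4.5]dec-7-en-8-yl]oxy}silane, via homofarnesylmagnesium bromide 8 (not isolated), via bromomagnesium enolate 9 (not isolated)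
Conditions: 7, Mg, Et2O, rt; then 3, CuBr·SMe2 (5 mol %), (S,R,R)-L1 (10 mol %), Et2O, −78 °C, slow addition of 8; then Me3SiCl, Et3N, DMPU, −78 → 0 °C
Reagents that add atoms: chlorotrimethylsilane, C[Si](C)(C)Cl
Why: Copper-catalysed asymmetric conjugate addition of a Grignard reagent to a cyclic α-substituted enone: the chiral phosphoramidite–copper complex should select one face of C6 (the future C9) and set its R configuration, and O-silylation of magnesium enolate 9 stores the enolate as the C7=C8 (future C10=C5) regioisomer only.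

Step 7
Reactants: 10 trimethyl{[(6R)-7-methyl-6-HF-1,4-dioxaspiro[4.5]dec-7-en-8-yl]oxy}silane; 11 ethyl vinyl ketone
Product: 15 (9R,10R)-8,8-ethylenedioxy-4,10-dimethyl-9-HF-octal-4-en-3-one (10β-CH3, 9β-chain), via C5 lithium enolate 12 (not isolated), via 1,5-diketone 13 (not isolated), via ketol 14 (not isolated)
Conditions: MeLi, THF, 0 °C → rt; 11, −78 → −20 °C; then KOH, MeOH, rt → 60 °C (crude adduct, no purification)
Reagents that add atoms: none
Why: MeLi cleaves the O–Si bond of 10 and releases the C5=C10 lithium enolate 12, which adds through C10 to the terminal carbon of 11 (Michael addition, forms C1–C10) to give 1,5-diketone 13; the closest known reaction type is the Robinson annulation of a regiospecific enolate regenerated from its silyl enol ether after a conjugate addition. With KOH in methanol the C4 enolate of the ethyl ketone attacks the C5 carbonyl, a 6-(enolexo)-exo-trig aldol closure that forms ring A as ketol 14, and E1cB loss of water gives the C4=C5 enone. The one new stereocentre, quaternary C10, is controlled by the neighbouring C9 stereocentre: in the half-chair enolate the C9 chain sits pseudoaxial to escape A(1,2) strain against the C10 methyl, and the enone should add axially to the opposite face, so that the new C1 branch ends trans to the chain and the C10 methyl cis to it. Regioselectivity (bond formation at C10 and not at C6) is needed and is secured because 12 is formed only from the C5=C10 silyl enol ether in an aprotic medium at low temperature, where enolate equilibration is slow. The aldol must close on C5 and not on C8, which the dioxolane at C8 guarantees, and the same dioxolane keeps the C8 carbonyl for the last step.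

Step 8
Reactants: 15 (9R,10R)-8,8-ethylenedioxy-4,10-dimethyl-9-HF-octal-4-en-3-one
Product: 17 (5R,9R,10S)-8,8-ethylenedioxy-4,4,10-trimethyl-9-HF-trans-decal-3-one (5α-H, 9β-chain, 10β-CH3), via C3 lithium enolate 16 (not isolated)
Conditions: Li, NH3(l)/THF, t-BuOH (1 equiv), −78 °C; then MeI (excess), −78 → −33 °C
Reagents that add atoms: iodomethane, CI
Why: Dissolving-metal reductive alkylation of an enone: two-electron reduction and axial protonation of C5 on the face opposite the 10β-methyl group should give the trans ring fusion (5α-H), and the remaining C3–C4 lithium enolate 16 is methylated at C4 to complete the gem-dimethyl pair, while the ketal and the isolated alkenes are inert to lithium in ammonia.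

Step 9
Reactants: 17 (5R,9R,10S)-8,8-ethylenedioxy-4,4,10-trimethyl-9-HF-trans-decal-3-one
Product: 18 (3S,5R,9R,10S)-8,8-ethylenedioxy-4,4,10-trimethyl-9-HF-trans-decalin-3-ol (3β-OH)
Conditions: NaBH4, MeOH/THF, 0 °C
Reagents that add atoms: none
Why: Hydride reduction of a hindered cyclohexanone: borohydride should attack axially from the α face, away from the axial 4β- and 10β-methyl groups, to give the equatorial 3β-alcohol.

Step 10
Reactants: 18 (3S,5R,9R,10S)-8,8-ethylenedioxy-4,4,10-trimethyl-9-HF-trans-decalin-3-ol
Product: 19 (3S,5R,9R,10S)-3-hydroxy-4,4,10-trimethyl-9-HF-trans-decal-8-one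
Conditions: PPTS, acetone/H2O, 55 °C
Reagents that add atoms: water, O
Why: Mild acid-catalysed hydrolysis of the dioxolane should release the C8 ketone; C9 becomes epimerisable but its equatorial β-chain is the thermodynamically preferred arrangement, and the buffered aqueous acid is too weak to protonate the trisubstituted alkenes or start a cation–olefin cyclisation.

Step 11
Reactants: 19 (3S,5R,9R,10S)-3-hydroxy-4,4,10-trimethyl-9-HF-trans-decal-8-one
Product: 20 (2S,4aR,5S,8aR)-1,1,4a-trimethyl-6-methylidene-5-[(3E,7E)-4,8,12-trimethyltrideca-3,7,11-trien-1-yl]decahydronaphthalen-2-ol (target; 3S,5R,9S,10R in target numbering)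
Conditions: Ph3PCH3Br, KOtBu (excess), THF, rt → 60 °C
Reagents that add atoms: methyltriphenylphosphonium bromide, C[P+](c1ccccc1)(c1ccccc1)c1ccccc1.[Br-]
Why: Wittig methylenation with excess ylide (one equivalent is spent on the C3 alkoxide) should convert the C8 ketone into the exocyclic methylene, and any base-mediated equilibration at C9 favours the equatorial chain already present.

**Compound list**
1 | 1,4-dioxaspiro[4.5]dec-6-en-8-one | O=C1C=CC2(CC1)OCCO2 | starting material
2 | 7-iodo-1,4-dioxaspiro[4.5]dec-6-en-8-one | O=C1CCC2(C=C1I)OCCO2 | intermediate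
3 | 7-methyl-1,4-dioxaspiro[4.5]dec-6-en-8-one | CC1=CC2(CCC1=O)OCCO2 | intermediate
4 | (2E,6E)-farnesyl bromide | CC(C)=CCC/C(C)=C/CC/C(C)=C/CBr | starting material
5 | dimethyl(propan-2-yloxy)[(3E,7E)-4,8,12-trimethyltrideca-3,7,11-trien-1-yl]silane | CC(C)O[Si](C)(C)CC/C=C(\C)CC/C=C(\C)CCC=C(C)C | intermediate
6 | (3E,7E)-homofarnesol | OCC/C=C(\C)CC/C=C(\C)CCC=C(C)C | intermediate
7 | (3E,7E)-homofarnesyl bromide | BrCC/C=C(\C)CC/C=C(\C)CCC=C(C)C | intermediate
8 | (3E,7E)-homofarnesylmagnesium bromide | Br[Mg]CC/C=C(\C)CC/C=C(\C)CCC=C(C)C | intermediate (not isolated)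
9 | bromomagnesium (6R)-7-methyl-6-HF-1,4-dioxaspiro[4.5]dec-7-en-8-olate | CC1=C(O[Mg]Br)CCC2(OCCO2)[C@@H]1CC/C=C(\C)CC/C=C(\C)CCC=C(C)C | intermediate (not isolated)
10 | trimethyl{[(6R)-7-methyl-6-HF-1,4-dioxaspiro[4.5]dec-7-en-8-yl]oxy}silane | CC1=C(O[Si](C)(C)C)CCC2(OCCO2)[C@@H]1CC/C=C(\C)CC/C=C(\C)CCC=C(C)C | intermediate
11 | ethyl vinyl ketone (pent-1-en-3-one) | CCC(=O)C=C | starting material
12 | lithium (6R)-7-methyl-6-HF-1,4-dioxaspiro[4.5]dec-7-en-8-olate | CC1=C(O[Li])CCC2(OCCO2)[C@@H]1CC/C=C(\C)CC/C=C(\C)CCC=C(C)C | intermediate (not isolated)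
13 | (6R,7R)-7-methyl-7-(3-oxopentyl)-6-HF-1,4-dioxaspiro[4.5]decan-8-one | CCC(=O)CC[C@@]1(C)C(=O)CCC2(OCCO2)[C@@H]1CC/C=C(\C)CC/C=C(\C)CCC=C(C)C | intermediate (not isolated)
14 | ring A ketol, 8,8-ethylenedioxy-5-hydroxy-4,10β-dimethyl-9β-HF-decal-3-one (mixture at C4 and C5) | CC1C(=O)CC[C@]2(C)[C@@H](CC/C=C(\C)CC/C=C(\C)CCC=C(C)C)C3(OCCO3)CCC12O | intermediate (not isolated)
15 | (9R,10R)-8,8-ethylenedioxy-4,10-dimethyl-9-HF-octal-4-en-3-one | CC1=C2CCC3(OCCO3)[C@H](CC/C=C(\C)CC/C=C(\C)CCC=C(C)C)[C@@]2(C)CCC1=O | intermediate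
16 | lithium C3 enolate of the 5α-H 4-methyl ketone (C3=C4) | CC1=C(O[Li])CC[C@]2(C)[C@@H](CC/C=C(\C)CC/C=C(\C)CCC=C(C)C)C3(OCCO3)CC[C@@H]12 | intermediate (not isolated)
17 | (5R,9R,10S)-8,8-ethylenedioxy-4,4,10-trimethyl-9-HF-trans-decal-3-one | CC1(C)C(=O)CC[C@]2(C)[C@@H](CC/C=C(\C)CC/C=C(\C)CCC=C(C)C)C3(OCCO3)CC[C@@H]12 | intermediate
18 | (3S,5R,9R,10S)-8,8-ethylenedioxy-4,4,10-trimethyl-9-HF-trans-decalin-3-ol | CC1(C)[C@@H](O)CC[C@]2(C)[C@@H](CC/C=C(\C)CC/C=C(\C)CCC=C(C)C)C3(OCCO3)CC[C@@H]12 | intermediate
19 | (3S,5R,9R,10S)-3-hydroxy-4,4,10-trimethyl-9-HF-trans-decal-8-one | CC1(C)[C@@H](O)CC[C@]2(C)[C@@H](CC/C=C(\C)CC/C=C(\C)CCC=C(C)C)C(=O)CC[C@@H]12 | intermediate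
20 | (2S,4aR,5S,8aR)-1,1,4a-trimethyl-6-methylidene-5-[(3E,7E)-4,8,12-trimethyltrideca-3,7,11-trien-1-yl]decahydronaphthalen-2-ol | C=C1CC[C@H]2C(C)(C)[C@@H](O)CC[C@]2(C)[C@H]1CC/C=C(\C)CC/C=C(\C)CCC=C(C)C | target

**Totals**
Total step count: 11. Longest linear sequence: 9 steps (steps 3–11, from farnesyl bromide 4).

**Steps most likely to fail**

1. Step 7 (key step). Ethyl vinyl ketone may polymerise anionically, and the first-formed adduct enolate or the acceptor's α-protons may transfer a proton to 12, which returns ketone and scrambles the enolate regiochemistry; facial control at C10 may also be incomplete. The fallback changes the acceptor to one with a removable α-silyl group. (1-Bromovinyl)trimethylsilane is converted to its Grignard reagent and added to propanal to give 2-(trimethylsilyl)pent-1-en-3-ol F1, which Dess–Martin periodinane should oxidise to 2-(trimethylsilyl)pent-1-en-3-one F2. The fallback sets out from 10: enolate 12 is released with MeLi as before and added to F2 at −78 °C. The adduct is an α-silyl-stabilised enolate that should neither add to more acceptor nor exchange protons, and work-up gives the α-silyl 1,5-diketone F3. KOH in aqueous methanol should then remove the silyl group and carry the material through 13 and 14 to enone 15, where the route is rejoined. The bulkier acceptor should also sharpen the preference for attack anti to the C9 chain.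

2. Step 6. The β-carbon is flanked by the ketal carbon and faces an α-methyl group, so addition may be slow; ligand-free background addition or 1,2-addition could then compete and erode the enantioselectivity. The fallback gives up asymmetric catalysis for a resolution. It sets out from 3 and 8: addition with CuBr·SMe2 (10 mol %) in THF at −78 °C without chiral ligand should give the racemic bromomagnesium enolate F4, and Me3SiCl with Et3N then gives the racemic silyl enol ether F5. Under the conditions of step 7, F5 should pass through the racemic lithium enolate F6, the racemic 1,5-diketone F7 and the racemic ketol F8 to the racemic enone F9; its relative configuration is substrate-controlled and unaffected. Preparative chromatography of F9 on a polysaccharide-carbamate chiral stationary phase (the enone chromophore allows UV detection) should separate 15 from the unwanted (9S,10S) enantiomer F10. The absolute configuration would be assigned by Mosher ester analysis at the stage of 18. The route is rejoined at 15.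

3. Step 8. Enolate 16 may be protonated by ammonia, tert-butanol or product ketone before it is methylated, the C3 carbonyl may be over-reduced, or the product may be methylated again at C2. The fallback separates reduction from alkylation. It sets out from 15: after reduction with Li in NH3/THF (t-BuOH, 1 equiv) the ammonia is evaporated and the enolate is silylated with Me3SiCl and Et3N in THF to give the C3 trimethylsilyl enol ether F11, which can be purified. MeLi in THF then regenerates enolate 16 free of amide and alkoxide bases, and MeI with DMPU should give 17, where the route is rejoined.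

**Further compounds**
F1 | step 7 | 2-(trimethylsilyl)pent-1-en-3-ol (racemic) | CCC(O)C(=C)[Si](C)(C)C
F2 | step 7 | 2-(trimethylsilyl)pent-1-en-3-one | CCC(=O)C(=C)[Si](C)(C)C
F3 | step 7 | (6R,7R)-7-methyl-7-[3-oxo-2-(trimethylsilyl)pentyl]-6-HF-1,4-dioxaspiro[4.5]decan-8-one (mixture at the silyl-bearing carbon) | CCC(=O)C(C[C@@]1(C)C(=O)CCC2(OCCO2)[C@@H]1CC/C=C(\C)CC/C=C(\C)CCC=C(C)C)[Si](C)(C)C
F4 | step 6 | racemic bromomagnesium 7-methyl-6-HF-1,4-dioxaspiro[4.5]dec-7-en-8-olate | CC1=C(O[Mg]Br)CCC2(OCCO2)C1CC/C=C(\C)CC/C=C(\C)CCC=C(C)C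
F5 | step 6 | racemic trimethyl[(7-methyl-6-HF-1,4-dioxaspiro[4.5]dec-7-en-8-yl)oxy]silane | CC1=C(O[Si](C)(C)C)CCC2(OCCO2)C1CC/C=C(\C)CC/C=C(\C)CCC=C(C)C
F6 | step 6 | racemic lithium 7-methyl-6-HF-1,4-dioxaspiro[4.5]dec-7-en-8-olate | CC1=C(O[Li])CCC2(OCCO2)C1CC/C=C(\C)CC/C=C(\C)CCC=C(C)C
F7 | step 6 | racemic 1,5-diketone (13 and its enantiomer) | CCC(=O)CC[C@@]1(C)C(=O)CCC2(OCCO2)[C@@H]1CC/C=C(\C)CC/C=C(\C)CCC=C(C)C.CCC(=O)CC[C@]1(C)C(=O)CCC2(OCCO2)[C@H]1CC/C=C(\C)CC/C=C(\C)CCC=C(C)C
F8 | step 6 | racemic ring A ketol (14 and its enantiomer, mixture at C4 and C5) | CC1C(=O)CC[C@]2(C)[C@@H](CC/C=C(\C)CC/C=C(\C)CCC=C(C)C)C3(OCCO3)CCC12O.CC1C(=O)CC[C@@]2(C)[C@H](CC/C=C(\C)CC/C=C(\C)CCC=C(C)C)C3(OCCO3)CCC12O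
F9 | step 6 | racemic enone (15 and its enantiomer) | CC1=C2CCC3(OCCO3)[C@H](CC/C=C(\C)CC/C=C(\C)CCC=C(C)C)[C@@]2(C)CCC1=O.CC1=C2CCC3(OCCO3)[C@@H](CC/C=C(\C)CC/C=C(\C)CCC=C(C)C)[C@]2(C)CCC1=O
F10 | step 6 | (9S,10S)-8,8-ethylenedioxy-4,10-dimethyl-9-HF-octal-4-en-3-one (enantiomer of 15) | CC1=C2CCC3(OCCO3)[C@@H](CC/C=C(\C)CC/C=C(\C)CCC=C(C)C)[C@]2(C)CCC1=O
F11 | step 8 | C3 trimethylsilyl enol ether of the 5α-H 4-methyl ketone (C3=C4) | CC1=C(O[Si](C)(C)C)CC[C@]2(C)[C@@H](CC/C=C(\C)CC/C=C(\C)CCC=C(C)C)C3(OCCO3)CC[C@@H]12
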